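**Small charge.** A small charge of second nucleophile, 0.600 equiv against 4.00 equiv of first nucleophile, was what I watched in this flask, which repeats the dawn run with twice the protic impurity.

in all of them: substrate 0.025 M
- dawn: first nucleophile 4 equiv; second nucleophile 0.60 equiv; protic impurity 0.0063 M; run made earlier
- flask: first nucleophile 4.00 equiv; second nucleophile 0.600 equiv; protic impurity 0.0125 M; time 10 d

dawn run (percent of the substrate charged)

| time / h | target / % | other capture product / % | substrate / % |
|---|---|---|---|
| 4.00 | 58 | 9 | 34 |
| 6.00 | 77 | 3 | 20 |
| 10.0 | 86 | 8 | 8 |
| 20.0 | 93 | 8 | 0 |
| 30.0 | 95 | 6 | 2 |
| 50.0 | 92 | 7 | 3 |

(readings scatter by 2 percentage points)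

- share of target in target plus other capture product at 12 min
- share of target in target plus other capture product at 6.0 h
- share of target in target plus other capture product at 10 d

- no earlier run changes the charge of protic impurity; that part of a forecast is a guess

**Catch time.** In the dawn run substrate fell to 20% by 6.00 h, which I read as a first-order capture pace of 0.268 h⁻¹. The other capture product scattered around a mean of 6.83% from the first reading on. I took it to come from the second nucleophile, so the selectivity at any moment compares two capture rates, and that comparison should drift towards target as c(second nucleophile) falls. I named the catch time: that plateau divided by the capture pace, 15.3 min. It is how long capture at the opening pace takes to equal the whole plateau.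

**Early share.** If the other capture product is made within a window of time constant W, its opening share of capture is the catch time over W. The 4.00 h reading already stood at the plateau within scatter, so I put W at 2.00 h or less, half that time. Since 12 min lies inside that window, I expected an early share of target of about 87.3% or lower, rising late towards 93.2%. What the added protic impurity does to W stayed a guess.

**The forecast.** The forecast gave 91%, 92% and 93%, on the ground of “no visible drift”. Its early figure stood above mine, with a range from 78% to 97%.

**The result.** The flask gave 75.7%, 92.5% and 93.8%, so the forecast's early figure was 15 percentage points too high and its later two held. At 1.00 d the other capture product stood at 6.20%, with second nucleophile down to 1.31% of its charge. Scaled to this flask's final 6.20% at the dawn capture pace, the catch time is 13.9 min, and the share at 12 min, taken as the opening one, then gives W = 0.951 h.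

    substrate ⇌ intermediate (K = 0.00960, k = 0.370 h⁻¹)
    first nucleophile + intermediate → target (k = 1100 M⁻¹ h⁻¹)
    second nucleophile + intermediate → other capture product (k = 2900 M⁻¹ h⁻¹)
    2 second nucleophile → homo dimer (k = 52.0 M⁻¹ h⁻¹)
    second nucleophile ⇌ dormant form (K = 2.70, k = 0.280 h⁻¹)
    second nucleophile + protic impurity → quenched reagent (k = 30.0 M⁻¹ h⁻¹)

**Second flask.** In the neighbour flask with 1.00 equiv of second nucleophile, the final 8.05% of other capture product gives a catch time of 18.0 min. Taking the same W for that neighbour flask, I get an early share of target of 68.5%. The computed share in that neighbour flask at 12 min is 66.8%.

All runs stem from a simulated flask on assumed constants, and the scatter is random.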